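## The problem

The target is an ether-bridged eunicellane. It is numbered here so that C1/C10 is the ring fusion, C2 and C9 are the ether carbons, C3 is the lactone carbinol, C6=C7 the alkene, C11 the acetoxy carbon and C14–C15(CH3)–C16 the lactone arm. Four rings share a small core: a cyclohexane (C1, C10–C14) is cis-fused to a tetrahydrofuran (C1, C2, O, C9, C10), the ether oxygen also spans a nine-membered oxonene (C2–C9) with a (Z)-trisubstituted alkene, and a seven-membered lactone ties the C3 oxygen to C16 across the C1–C14 bond. There are eight stereocentres (1S,2S,3S,9S,10R,11R,14R,15R), seven of them in one contiguous array. Within that array relay is possible: C14 can set C1 (trans on the ring), C1 can set C10 and C9 through a tether across the ether oxygen, the ether oxygen at C2 can set C3 by chelation, and C9 can set C11 if oxygen is delivered from the C9 side chain. C15 lies outside the ring and needs a reagent to set it. The tertiary C11 acetate, the lactone on a tertiary carbinol beside epimerisable C15, any β-alkoxy ketone at C7 (β-elimination at C9 opens the ether) and the strained (Z)-alkene under acid all call for mild late steps, with the acetate put on last. The feature that opens the route is the array O–C9–C10–C11–O, with the C11 oxygen and C9 on the same face of the cyclohexane and C11 tertiary: it is the imprint of a C10=C11 alkene adding to an oxocarbenium ion at C9, with the C11 cation quenched from the C9 side chain, where the future C7 sits three atoms away as a ketone.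

## Retrosynthesis

**Acetate.** The acyl C–O bond at C11 of 26 is cut first, giving tertiary alcohol 25. The acetate would not survive the organomagnesium and ylide steps needed for the ring, and it is the group most prone to elimination, so it is kept out of all earlier stages. The forward reaction must acylate a hindered tertiary hydroxyl without touching the lactone or the alkene.

**Oxonene.** In 25 the C6=C7 double bond is cut, opening the nine-membered ring to diene 24 with a but-3-enyl group on C3 and a 2-methylallyl group on C9. Cutting a C–O bond of the bridge would ask for etherification to a nine-membered ring, and cutting C3–C4 or C7–C8 would leave a stereodefined trisubstituted alkene to be made in an open chain. The alkene cut leaves two terminal alkenes, each traceable to a carbonyl group. The forward ring-closing metathesis must form a trisubstituted alkene in a nine-membered ring; the cis-2,5-tetrahydrofuran and the lactone hold both chains on one side, and the ring size admits only the (Z)-alkene.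

**C7 methylene and its mask.** The C7 methylene of 24 is taken back to the ketone of 23 (Wittig transform), and 23 to the cyclic methyl ketal 22, in which C7 and the C11 oxygen are tied together. The ketone is needed twice, as the trap in the key step and as the source of the alkene carbon, but it cannot be free while C3 is built. One acid-labile ketal covering both the carbonyl group and the tertiary hydroxyl is cheaper than two protecting groups.

**C3 and the lactone.** In 22 the C3–C4 bond and the lactone C16–O bond are cut together, leading to methyl ketone 19 and but-3-enylmagnesium bromide 20. The reverse order (methyl addition to a butenyl ketone) would give the C3 epimer from the same chelate, and lactonisation by carboxyl activation would cost two more steps. The forward addition must pass through the five-membered magnesium chelate between the ring oxygen at C2 and the C3 carbonyl, so that the reagent enters on the side of H2 and sets 3S. The alkoxide must then close the seven-membered lactone on the C16 ester.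

**C3 carbonyl.** The ketone of 19 is traced to the isopropenyl group of ketal 18 (ozonolysis transform), and 18 to hydroxy ketone 17. Carrying C3 as an alkene through the key step avoids an α-alkoxy ketone under Lewis acid, and the isopropenyl group comes in one piece from methacrolein 7.

**Key cut.** Hydroxy ketone 17 is cut at O–C9, C9–C10 and C11–O, giving cyclohexenyl carbinol 12 and 4,4-dimethoxybutan-2-one 13. Closing the tetrahydrofuran by displacement at C2 or C9 would need C9, C10 and C11 already in place. This cut instead removes a ring, three stereocentres and four carbons at once, and leaves a monocyclic precursor with only C1, C2, C14 and C15 defined. The forward step must form the oxocarbenium ion on the C2 oxygen, close the five-membered ring through C10 and not a six-membered ring through C11, and return oxygen to C11 on the face of C9. That last demand is why the trap is the side-chain carbonyl group: an external nucleophile would add anti to C9.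

**Alkene position.** The C10=C11 alkene of 12 is traced through tosylhydrazone 10 to the enone of aldol adduct 9. Reduction with allylic transposition moves the double bond from C11=C12 to C10=C11 and erases the carbonyl oxygen. The ketone thus serves the aldol and then disappears; a direct route to 12 would need a regiodefined allyl anion at C1.

**C1–C2 bond.** Adduct 9 is cut at C1–C2 to keto ester 6 and methacrolein 7. The ring-fixed (E)-enolate 8 must add trans to the C14 side chain and give the anti aldol, which is the C1/C2 relationship of the target.

**C15.** The C15 centre of 6 is traced through acid 5 to acrylic acid 4 (hydrogenation transform). C15 is the one centre the ring cannot control, and a 2-substituted acrylic acid is the substrate class for which carboxylate-directed asymmetric hydrogenation is most dependable.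

**Chiral pool.** Acid 4 goes back through enal 3 and allylic chloride 2 to (R)-carvone 1 by oxidation of the isopropenyl methyl group. Carvone supplies the six ring carbons, the C11 methyl group, C15, C16, the C15 methyl group and the C14 configuration.

## Roads not taken

**Alternative 1:** The cut is C7–C8 of the oxonene. Diiodide A1, with a primary iodide at C8 and a (Z)-alkenyl iodide at C7, would be closed to silyl ether A2 by zinc insertion into the C8–I bond (zinc dust, LiCl) and intramolecular coupling with PdCl2(dppf).
- Merits: the alkene geometry is fixed in A1 and carried over with retention, so nothing rests on ring strain; A2 is two steps (desilylation, acetylation) from the target.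
- Weak points: the C8 organozinc is β to the ring oxygen at C9 and can open the tetrahydrofuran by β-elimination; insertion must distinguish the alkyl from the alkenyl iodide; closure through a ten-membered palladacycle competes with reduction and dimerisation. A1 also needs a stereodefined trisubstituted alkenyl iodide on top of the whole tricyclic core, for which this road offers no construction.
- Comparison: in control of alkene geometry this road is better than the metathesis of step 15. The chosen plan sets against it that C7 and C8 arrive with the core in the key step, and that the ring closure then needs only one methylenation as preparation.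

**Alternative 2:** The cut is C1–C10 together with C11–O, opening the cyclohexane to the fourteen-membered epoxy diene A3. BF3·OEt2 with acetic acid would open the cis-epoxide at C1, C10=C11 would bond to C1 across the ring, and acetic acid would take the C11 cation, giving bicycle A4 with the C2 hydroxyl and the C11 acetate in place.
- Merits: biomimetic; the six-membered ring, three stereocentres and the tertiary acetate come in one step, so the hindered acetylation of step 16 is avoided. In that respect it is better than the chosen plan.
- Weak points: only the conformation of a fourteen-membered ring decides which epoxide carbon opens, which alkene attacks and which faces of C10 and C11 react. Anti addition of C1 and acetate across C10=C11 fits the target only from the (Z)-alkene, and hydride shifts, proton loss and attack by C6=C7 compete. A3 itself carries five stereocentres, two of them remote, and two defined alkenes in a macrocycle. After A4 the ether bridge (displacement at C9 with inversion) and the lactone are still to be made.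
- Comparison: if it worked it would be the shortest road, and it matches the chosen plan in setting C1, C10 and C11 together. The chosen plan sets against it that each of those selectivities is taken from a tether on a six-membered ring and not from a macrocyclic conformation.

**Alternative 3:** The cut is C8–C9, with O–C6 re-formed in the reverse sense, tracing the oxa-bridged nine-membered ring to pyranyl diazoketone A5. Cu(hfacac)2 (copper bis(hexafluoroacetylacetonate)) would generate a carbenoid at C9 that bonds to the pyran oxygen; the oxonium ylide then shifts [2,3] across the isopropenyl group at C6 (C8–C9 forms, O–C6 breaks) to give the (Z)-oxabicyclic ketone A6.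
- Merits: the medium ring, the bridging ether and the (Z)-alkene come in one step from a six-membered ring, by a reaction type established for exactly this bicycle. The hardest ring is secured early and not in the penultimate step; in this respect it is better than the chosen plan.
- Weak points: the (Z)/(E) outcome depends on the catalyst, and [1,2]-shift and C–H insertion compete. The cyclohexane with the quaternary C11 carbinol, C14 and C15 must then be annulated onto C1–C10 of A6, which means a diene synthesis, a cycloaddition and several adjustments; C15 and the lactone are not addressed.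
- Comparison: the chosen plan sets against the early ring closure that the cyclohexane, C14 and C15 come from carvone and one hydrogenation, that C9, C10 and C11 are set in one step, and that the total is shorter. It pays with a late medium-ring closure.

Key step: step 9

Remark on the chemistry: eunicellane locants (as defined under "The problem") are used for every intermediate, so each carbon keeps its number from 1 to 26.
Remark on the chemistry: hydroxy ketones 17 and 23 are written in the open form; each may rest partly as its six-membered hemiketal, which reacts on in the same way.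

## Route

Step 1
Reactants: 1 (R)-(−)-carvone
Product: 2 (5R)-5-(3-chloroprop-1-en-2-yl)-2-methylcyclohex-2-en-1-one
Conditions: Ca(OCl)2, CO2 (solid), CH2Cl2/H2O, 0 °C
Reagents that add atoms: calcium hypochlorite, [Ca+2].[O-]Cl.[O-]Cl
Why: Ene-type allylic chlorination by HOCl formed in the flask; the electron-rich 1,1-disubstituted alkene reacts and the enone alkene does not, and the stereocentre (C14) is not touched.

Step 2
Reactants: 2 (5R)-5-(3-chloroprop-1-en-2-yl)-2-methylcyclohex-2-en-1-one
Product: 3 2-[(1R)-4-methyl-5-oxocyclohex-3-en-1-yl]prop-2-enal
Conditions: Me3NO, NaI (cat.), DMSO, 25 °C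
Reagents that add atoms: trimethylamine N-oxide, C[N+](C)(C)[O-]
Why: Kornblum-type oxidation of an allylic halide with an amine N-oxide (Ganem variant): displacement at the activated CH2 by the N-oxide oxygen, then elimination of trimethylamine, gives the enal.

Step 3
Reactants: 3 2-[(1R)-4-methyl-5-oxocyclohex-3-en-1-yl]prop-2-enal
Product: 4 2-[(1R)-4-methyl-5-oxocyclohex-3-en-1-yl]prop-2-enoic acid
Conditions: NaClO2, NaH2PO4, 2-methyl-2-butene, t-BuOH/H2O, 0 → 25 °C
Reagents that add atoms: sodium chlorite, [Na+].[O-]Cl=O
Why: Pinnick oxidation converts the enal to the acrylic acid without touching either alkene; the scavenger removes HOCl.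

Step 4
Reactants: 4 2-[(1R)-4-methyl-5-oxocyclohex-3-en-1-yl]prop-2-enoic acid
Product: 5 (2R)-2-[(1R)-4-methyl-5-oxocyclohex-3-en-1-yl]propanoic acid
Conditions: Ru(OAc)2[(R)-BINAP] (1 mol %), H2 (50 atm), MeOH, 25 °C
Reagents that add atoms: none
Why: Carboxylate-directed asymmetric hydrogenation of a 2-substituted acrylic acid (Noyori type); the (R)-BINAP catalyst is expected, by the sense established for this substrate class, to deliver hydrogen to the face that gives 15R. The enone alkene and the ketone carry no directing carboxylate and should stay intact.

Step 5
Reactants: 5 (2R)-2-[(1R)-4-methyl-5-oxocyclohex-3-en-1-yl]propanoic acid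
Product: 6 methyl (2R)-2-[(1R)-4-methyl-5-oxocyclohex-3-en-1-yl]propanoate
Conditions: MeI, K2CO3, DMF, 25 °C
Reagents that add atoms: iodomethane, CI
Why: O-Alkylation of the carboxylate; the base is too weak to epimerise C15 or enolise the enone.

Step 6
Reactants: 6 methyl (2R)-2-[(1R)-4-methyl-5-oxocyclohex-3-en-1-yl]propanoate; 7 methacrolein
Product: 9 methyl (2R)-2-[(1R,2R)-2-[(1S)-1-hydroxy-2-methylprop-2-en-1-yl]-4-methyl-3-oxocyclohex-4-en-1-yl]propanoate, via lithium dienolate 8 (not isolated)
Conditions: LiN(i-Pr)2, THF, −78 °C; then 7, −78 °C; AcOH quench at −78 °C
Reagents that add atoms: none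
Why: Kinetic deprotonation at the α′-CH2 (C1) gives the cross-conjugated dienolate, the ketone being far more acidic than the hindered ester; the aldol addition then occurs anti to the C14 side chain, which sets C1. The ring-fixed (E)-enolate reacts through a Zimmerman–Traxler chair with the aldehyde substituent equatorial, which gives the anti aldol and sets C2 as S.

Step 7
Reactants: 9 methyl (2R)-2-[(1R,2R)-2-[(1S)-1-hydroxy-2-methylprop-2-en-1-yl]-4-methyl-3-oxocyclohex-4-en-1-yl]propanoate
Product: 10 C10 p-toluenesulfonylhydrazone of 9
Conditions: TsNHNH2, AcOH (cat.), EtOH, 25 °C
Reagents that add atoms: p-toluenesulfonyl hydrazide, Cc1ccc(cc1)S(=O)(=O)NN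
Why: Hydrazone condensation at the enone carbonyl under near-neutral conditions, mild enough to avoid retro-aldol cleavage and dehydration of the β-hydroxy ketone.

Step 8
Reactants: 10 C10 p-toluenesulfonylhydrazone of 9
Product: 12 methyl (2R)-2-[(1R,2S)-2-[(1S)-1-hydroxy-2-methylprop-2-en-1-yl]-4-methylcyclohex-3-en-1-yl]propanoate, via allylic diazene 11 (not isolated)
Conditions: catecholborane (3 equiv), CHCl3, 0 → 25 °C; then NaOAc·3H2O, reflux
Reagents that add atoms: none
Why: Reductive 1,3-transposition of an enone tosylhydrazone: hydride adds at C10, sulfinate is lost, and the diazene passes hydrogen to C12 in a retro-ene step with loss of N2, leaving the alkene at C10=C11. The ester and the isopropenyl group are inert to catecholborane at this temperature, the free hydroxyl only consumes one equivalent, and C1 and C2 are not touched.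

Step 9
Reactants: 12 methyl (2R)-2-[(1R,2S)-2-[(1S)-1-hydroxy-2-methylprop-2-en-1-yl]-4-methylcyclohex-3-en-1-yl]propanoate; 13 4,4-dimethoxybutan-2-one
Product: 17 methyl (2R)-2-[7-hydroxy-7-methyl-1-(2-oxopropyl)-3-(prop-1-en-2-yl)octahydroisobenzofuran-4-yl]propanoate (eunicellane 1S,2S,9S,10R,11R,14R,15R), via trimethylsilyl ether 14 (not isolated), via mixed acetal 15 (not isolated), via cyclic oxocarbenium triflate 16 (not isolated)
Conditions: Me3SiOTf (1.05 equiv), 2,6-lutidine, CH2Cl2, −78 °C; then 13, Me3SiOTf (1.2 equiv), −78 → −40 °C; then aq HCl/THF, 0 °C; NaHCO3
Reagents that add atoms: water, O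
Why: Proposed new method: silylation of the C2 hydroxyl, Me3SiOTf-catalysed exchange with 13 to the mixed acetal and loss of the second methoxy group give the (E)-oxocarbenium ion at C9; C10 of the trisubstituted alkene attacks it, the charge moves to tertiary C11 and is quenched at once by the side-chain ketone oxygen to give the six-membered oxocarbenium ion, which water opens to the C11 alcohol and the C7 ketone; the closest known reaction types are the Prins cyclisation of homoallylic alcohols bearing trisubstituted alkenes to 2,5-cis tetrahydrofurans and the Lewis-acid-induced stepwise [4+2] addition of enones to alkenes, in which a carbonyl oxygen likewise closes onto the cation, but their union on a β-keto acetal is untested. The tetrahydrofuran closes in the 5-exo mode with respect to C10=C11 (the C9=O+ bond lies inside the ring), and it is preferred over the pyran because only this closure leads to a tertiary cation; the transient second ring closes by six-membered attack of oxygen on C11. C10 is set by the tether: C9 can reach the alkene only on the face of C1 that carries C2, so the ring fusion is cis. C9 is set in the envelope transition state of the (E)-oxocarbenium ion, in which the isopropenyl group at C2 and the acetonyl group at C9 are both pseudo-equatorial, giving the 2,5-cis ether. C11 is set by the tether from C9, which is axial on the cyclohexyl cation because C2 and C15 hold the equatorial positions at C1 and C14, so the ketone oxygen reaches only the lobe of C11 syn to C9, whereas an external nucleophile would add anti and give the 11-epimer. The selectivities needed are five- over six-membered closure, capture over proton loss at C11, and cyclisation over 2-oxonia-Cope cleavage of C1–C2; they rest on the tertiary cation, the proximity of the carbonyl group, and low temperature without free acid or base after the silylation.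

Step 10
Reactants: 17 hydroxy ketone (product of step 9)
Product: 18 cyclic methyl ketal of 17 (C7 bonded to OCH3 and CH3 and C8 and the C11 oxygen)
Conditions: HC(OMe)3, MeOH, PPTS (cat.), 25 °C
Reagents that add atoms: trimethyl orthoformate, COC(OC)OC
Why: Acid-catalysed ketalisation of a δ-hydroxy ketone to the six-membered methyl ketal masks the C7 carbonyl and the C11 hydroxyl in one operation; any hemiketal or enol ether form of 17 funnels to the same product, and the C7 configuration is of no consequence.

Step 11
Reactants: 18 cyclic methyl ketal of 17
Product: 19 C3 methyl ketone (isopropenyl group at C2 cleaved to acetyl)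
Conditions: O3, CH2Cl2, −78 °C; then Me2S, −78 → 25 °C
Reagents that add atoms: ozone, [O-][O+]=O
Why: Ozonolysis with reductive work-up of the only alkene in the molecule; the neutral conditions leave the α-alkoxy centre C2 and the ketal untouched.

Step 12
Reactants: 19 C3 methyl ketone; 20 but-3-enylmagnesium bromide
Product: 22 seven-membered lactone with C3 bearing methyl and but-3-enyl (3S) and the C7 methyl ketal retained, via bromomagnesium alkoxide 21 (not isolated)
Conditions: 20 (2 equiv), Et2O/THF, −78 °C; then warm to 40 °C; aq NH4Cl
Reagents that add atoms: none
Why: Cram-chelate Grignard addition: magnesium bridges the ring oxygen at C2 and the C3 carbonyl, and the reagent enters anti to C1 on the side of H2, which sets 3S; the methyl ketone reacts well ahead of the hindered ester. On warming, the tertiary alkoxide, held next to the C16 ester by the trans-diequatorial C1 and C14 substituents, closes the lactone by intramolecular transesterification.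

Step 13
Reactants: 22 lactone ketal
Product: 23 hydroxy ketone lactone (C11 hydroxyl and C9 acetonyl group restored)
Conditions: PPTS, acetone/H2O, 40 °C
Reagents that add atoms: water, O
Why: Mild acid hydrolysis of the mixed ketal through the same cyclic oxocarbenium ion as in step 9; the tertiary-alkyl lactone and the terminal alkene tolerate these conditions.

Step 14
Reactants: 23 hydroxy ketone lactone
Product: 24 diene with 2-methylallyl on C9 and but-3-enyl on C3
Conditions: Ph3PCH3Br, KOt-Bu, THF, 0 → 25 °C
Reagents that add atoms: methyltriphenylphosphonium bromide, C[P+](c1ccccc1)(c1ccccc1)c1ccccc1.[Br-]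
Why: Wittig methylenation of the methyl ketone, any hemiketal opening under the basic conditions as in olefination of lactols; the non-stabilised ylide at low temperature attacks the ketone faster than it enolises it or adds to the hindered lactone.

Step 15
Reactants: 24 diene
Product: 25 11-deacetyl target (tertiary alcohol with the oxonene closed)
Conditions: second-generation Grubbs catalyst RuCl2(=CHPh)(H2IMes)(PCy3) (10 mol %), CH2Cl2 (0.002 M), 40 °C
Reagents that add atoms: none
Why: Ring-closing metathesis starts at the monosubstituted alkene and closes onto the 1,1-disubstituted one with loss of ethene; the cis-2,5-tetrahydrofuran and the lactone hold the chains together, and the nine-membered ring admits only the (Z)-alkene.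

Step 16
Reactants: 25 11-deacetyl target
Product: 26 target compound
Conditions: Ac2O, Et3N, DMAP, CH2Cl2, 40 °C
Reagents that add atoms: acetic anhydride, CC(=O)OC(C)=O
Why: DMAP-catalysed acylation of the equatorial tertiary hydroxyl under basic conditions that spare the alkene, the ether and the lactone; no stereocentre is affected.

## Compound list

1 | (R)-(−)-carvone, (5R)-2-methyl-5-(prop-1-en-2-yl)cyclohex-2-en-1-one | CC1=CC[C@H](CC1=O)C(C)=C | starting material
2 | (5R)-5-(3-chloroprop-1-en-2-yl)-2-methylcyclohex-2-en-1-one | CC1=CC[C@H](CC1=O)C(=C)CCl | intermediate
3 | 2-[(1R)-4-methyl-5-oxocyclohex-3-en-1-yl]prop-2-enal | CC1=CC[C@H](CC1=O)C(=C)C=O | intermediate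
4 | 2-[(1R)-4-methyl-5-oxocyclohex-3-en-1-yl]prop-2-enoic acid | CC1=CC[C@H](CC1=O)C(=C)C(=O)O | intermediate
5 | (2R)-2-[(1R)-4-methyl-5-oxocyclohex-3-en-1-yl]propanoic acid | CC1=CC[C@H](CC1=O)[C@@H](C)C(=O)O | intermediate
6 | methyl (2R)-2-[(1R)-4-methyl-5-oxocyclohex-3-en-1-yl]propanoate | CC1=CC[C@H](CC1=O)[C@@H](C)C(=O)OC | intermediate
7 | methacrolein (2-methylprop-2-enal) | CC(=C)C=O | starting material
8 | lithium cross-conjugated dienolate of 6 (O–Li on C10, enolate double bond C1=C10; not isolated) | CC1=CC[C@@H]([C@@H](C)C(=O)OC)C=C1O[Li] | intermediate
9 | methyl (2R)-2-[(1R,2R)-2-[(1S)-1-hydroxy-2-methylprop-2-en-1-yl]-4-methyl-3-oxocyclohex-4-en-1-yl]propanoate (anti aldol; C1 side chain trans to C14 side chain) | CC1=CC[C@@H]([C@@H](C)C(=O)OC)[C@H]([C@H](O)C(C)=C)C1=O | intermediate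
10 | C10 p-toluenesulfonylhydrazone of 9 (C=N geometry not defined) | CC1=CC[C@@H]([C@@H](C)C(=O)OC)[C@H]([C@H](O)C(C)=C)C1=NNS(=O)(=O)c1ccc(C)cc1 | intermediate
11 | allylic diazene (C10–N=NH, C10 configuration not defined; not isolated) | CC1=CC[C@@H]([C@@H](C)C(=O)OC)[C@H]([C@H](O)C(C)=C)C1N=N | intermediate
12 | methyl (2R)-2-[(1R,2S)-2-[(1S)-1-hydroxy-2-methylprop-2-en-1-yl]-4-methylcyclohex-3-en-1-yl]propanoate (eunicellane 1S,2S,14R,15R) | CC1=C[C@@H]([C@H](O)C(C)=C)[C@H]([C@@H](C)C(=O)OC)CC1 | intermediate
13 | 4,4-dimethoxybutan-2-one | CC(=O)CC(OC)OC | starting material
14 | C2 trimethylsilyl ether of 12 (not isolated) | CC1=C[C@@H]([C@H](O[Si](C)(C)C)C(C)=C)[C@H]([C@@H](C)C(=O)OC)CC1 | intermediate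
15 | mixed methyl acetal of 12 at C9 (C2–O–CH(OCH3)–CH2–C(=O)CH3, both C9 epimers; not isolated) | CC1=C[C@@H]([C@H](OC(OC)CC(C)=O)C(C)=C)[C@H]([C@@H](C)C(=O)OC)CC1 | intermediate
16 | tricyclic oxocarbenium triflate (C11–O+=C7(CH3)–C8–C9; tetrahydrofuran closed; not isolated) | CC1=[O+][C@]2(C)CC[C@@H]([C@@H](C)C(=O)OC)[C@H]3[C@@H]2[C@H](C1)O[C@@H]3C(C)=C.[O-]S(=O)(=O)C(F)(F)F | intermediate
17 | hydroxy ketone, methyl (2R)-2-[7-hydroxy-7-methyl-1-(2-oxopropyl)-3-(prop-1-en-2-yl)octahydroisobenzofuran-4-yl]propanoate; eunicellane 1S,2S,9S,10R,11R,14R,15R; ring fusion cis, C2 and C9 substituents cis, C11 hydroxyl cis to C9 | O[C@]1(C)CC[C@@H]([C@@H](C)C(=O)OC)[C@H]3[C@@H]1[C@H](CC(C)=O)O[C@@H]3C(C)=C | intermediate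
18 | cyclic methyl ketal of 17 (ring O–C7–C8–C9–C10–C11; C7 bears OCH3 and CH3, configuration not defined; other centres as in 17) | COC1(C)O[C@]2(C)CC[C@@H]([C@@H](C)C(=O)OC)[C@H]3[C@@H]2[C@H](C1)O[C@@H]3C(C)=C | intermediate
19 | C3 methyl ketone (18 with acetyl in place of isopropenyl at C2) | COC1(C)O[C@]2(C)CC[C@@H]([C@@H](C)C(=O)OC)[C@H]3[C@@H]2[C@H](C1)O[C@@H]3C(C)=O | intermediate
20 | but-3-enylmagnesium bromide | C=CCC[Mg]Br | starting material
21 | bromomagnesium alkoxide (C3 bears CH3, but-3-enyl and OMgBr, 3S; not isolated) | COC1(C)O[C@]2(C)CC[C@@H]([C@@H](C)C(=O)OC)[C@H]3[C@@H]2[C@H](C1)O[C@@H]3[C@](C)(CCC=C)O[Mg]Br | intermediate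
22 | lactone ketal (seven-membered lactone from the C3 oxygen to C16; C3 bears CH3 and but-3-enyl, 3S; C7 methyl ketal) | COC1(C)O[C@]2(C)CC[C@@H]4[C@H]3[C@@H]2[C@H](C1)O[C@@H]3[C@](C)(CCC=C)OC(=O)[C@@H]4C | intermediate
23 | hydroxy ketone lactone (C11 hydroxyl, C9 acetonyl; eunicellane 1S,2S,3S,9S,10R,11R,14R,15R) | O[C@]1(C)CC[C@@H]2[C@H]3[C@@H]1[C@H](CC(C)=O)O[C@@H]3[C@](C)(CCC=C)OC(=O)[C@@H]2C | intermediate
24 | diene (C9 2-methylallyl, C3 but-3-enyl; centres as in 23) | O[C@]1(C)CC[C@@H]2[C@H]3[C@@H]1[C@H](CC(C)=C)O[C@@H]3[C@](C)(CCC=C)OC(=O)[C@@H]2C | intermediate
25 | 11-deacetyl target (tertiary alcohol, (6Z)-oxonene closed) | O[C@]1(C)CC[C@@H]2[C@H]3[C@@H]1[C@@H]1C/C(C)=C\CC[C@](C)(OC(=O)[C@@H]2C)[C@H]3O1 | intermediate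
26 | target compound (1S,2S,3S,9S,10R,11R,14R,15R,6Z) | CC(=O)O[C@]1(C)CC[C@@H]2[C@H]3[C@@H]1[C@@H]1C/C(C)=C\CC[C@](C)(OC(=O)[C@@H]2C)[C@H]3O1 | target

## Step count and weak points

Total: 16 steps. Longest linear sequence: 16 steps from 1 to 26; 7, 13 and 20 are commercial and enter directly.

**Step 9 (key step, proposed new method).** Three processes threaten it:
- proton loss from the C11 cation, or its capture by triflate, before the carbonyl oxygen closes;
- 2-oxonia-Cope cleavage of the C1–C2 bond, which is driven by the conjugated oxocarbenium ion it would give;
- elimination of methanol from the β-keto acetal to a vinylogous ester that ionises less readily.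

**Step 6.** The lithium aldol may show poor simple diastereoselection at C2 because the lithium transition state is loose, and the aldolate may revert on warming. The fallback sets out from 6 and returns at 9. Soft enolisation with (c-C6H11)2BCl and Et3N in Et2O at 0 °C gives dicyclohexylboron dienolate F1, whose short B–O bonds enforce a tight chair; addition of 7 at −78 °C and hydrolytic work-up should give the anti adduct 9.

**Step 12.** Lactonisation may stall at the magnesium alkoxide, since a tertiary alkoxide must attack an α-branched ester through a seven-membered transition state; longer heating would risk epimerisation at C15. The fallback sets out from 19 and returns at 22. The Grignard addition is quenched cold to give hydroxy ester F2; Me3SnOH in 1,2-dichloroethane at 80 °C cleaves the methyl ester without epimerisation to hydroxy acid F3; Yamaguchi lactonisation (2,4,6-trichlorobenzoyl chloride, Et3N, then DMAP in toluene at 80 °C) closes the ring by carboxyl activation.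

**Step 15.** Oligomerisation through the monosubstituted alkene may outrun closure onto the hindered 1,1-disubstituted alkene, because the ring is nine-membered and the product alkene trisubstituted. The fallback sets out from 23 and returns at 25, bypassing 24. Ozonolysis of the terminal alkene (O3, then PPh3) gives keto aldehyde F4, and intramolecular McMurry coupling (TiCl3, zinc–copper couple, 1,2-dimethoxyethane, reflux, slow addition) joins C6 and C7 directly. The ketone–aldehyde pair couples faster than the lactone carbonyl, and the ring again allows only the (Z)-alkene.

## Further compounds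

F1 | step 6 | dicyclohexylboron dienolate of 6 | CC1=CC[C@@H]([C@@H](C)C(=O)OC)C=C1OB(C1CCCCC1)C1CCCCC1
F2 | step 12 | hydroxy ester (C3 tertiary alcohol with but-3-enyl, C16 methyl ester, C7 methyl ketal) | COC1(C)O[C@]2(C)CC[C@@H]([C@@H](C)C(=O)OC)[C@H]3[C@@H]2[C@H](C1)O[C@@H]3[C@](C)(CCC=C)O
F3 | step 12 | hydroxy acid (F2 with the C16 carboxylic acid) | COC1(C)O[C@]2(C)CC[C@@H]([C@@H](C)C(=O)O)[C@H]3[C@@H]2[C@H](C1)O[C@@H]3[C@](C)(CCC=C)O
F4 | step 15 | keto aldehyde (23 with the C6 aldehyde in place of the vinyl group) | O[C@]1(C)CC[C@@H]2[C@H]3[C@@H]1[C@H](CC(C)=O)O[C@@H]3[C@](C)(CCC=O)OC(=O)[C@@H]2C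
A1 | alternative 1 | diiodide (C8 primary iodide, (Z)-C7 alkenyl iodide, C11 triethylsilyl ether) | CC[Si](CC)(CC)O[C@]1(C)CC[C@@H]2[C@H]3[C@@H]1[C@H](CI)O[C@@H]3[C@](C)(CC/C=C(/C)I)OC(=O)[C@@H]2C
A2 | alternative 1 | 11-O-triethylsilyl ether of 25 | CC[Si](CC)(CC)O[C@]1(C)CC[C@@H]2[C@H]3[C@@H]1[C@@H]1C/C(C)=C\CC[C@](C)(OC(=O)[C@@H]2C)[C@H]3O1
A3 | alternative 2 | fourteen-membered cis-1,2-epoxy (6Z,10Z)-diene with C3 triethylsilyl ether and C9 tert-butyldimethylsilyl ether | C1C/C(C)=C\[C@H](O[Si](C)(C)C(C)(C)C)C/C(C)=C\CC[C@](C)(O[Si](CC)(CC)CC)[C@H]2O[C@H]2[C@@H]1[C@@H](C)C(=O)OC
A4 | alternative 2 | eunicellane-type bicycle with C2 hydroxyl and C11 acetate | CC(=O)O[C@]1(C)CC[C@@H]([C@@H](C)C(=O)OC)[C@H]2[C@@H]1[C@H](O[Si](C)(C)C(C)(C)C)C/C(C)=C\CC[C@](C)(O[Si](CC)(CC)CC)[C@H]2O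
A5 | alternative 3 | pyranyl diazoketone (2,6-cis; C6 isopropenyl, C3 triethylsilyl ether) | [N-]=[N+]=CC(=O)C[C@@H]1O[C@H](C(C)=C)CC[C@]1(C)O[Si](CC)(CC)CC
A6 | alternative 3 | (Z)-11-oxabicyclo[6.2.1]undecenone (C10 ketone, C3 triethylsilyl ether) | O=C1C[C@@H]2O[C@H]1C/C(C)=C\CC[C@]2(C)O[Si](CC)(CC)CC
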